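The runs were computed from invented constants; noise was put on by code.

Leftover nucleophile stands in two forms, free and bound as protonated nucleophile, and the question for this flask is how they share it.

common to all: nucleophile 0.375 M

| flask | electrophile | free base | remark | time |
|---|---|---|---|---|
| south-west | 0.25 M | 0.25 M | the very flask that is asked about, followed so far |  |
| north | 0.50 M | 0.25 M | run made earlier |  |
| flask | 0.25 M | 0.250 M |  | 50 min |

| run | time / min | electrophile / % | target / % |
|---|---|---|---|
| south-west | 0.833 | 102 | 0 |
| south-west | 2.50 | 95 | 1 |
| south-west | 4.00 | 91 | 5 |
| south-west | 6.00 | 85 | 6 |
| south-west | 10.0 | 83 | 14 |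
| south-west | 12.0 | 79 | 16 |
| south-west | 15.0 | 76 | 19 |
| north | 8.00 | 82 | 12 |
| north | 15.0 | 73 | 16 |
| north | 20.0 | 74 | 17 |
| north | 30.0 | 60 | 24 |
| north | 40.0 | 58 | 22 |
| north | 50.0 | 55 | 26 |

(each reading ± 2 percentage points)

* part of the electrophile that has reacted at 50 min
* share of the unused nucleophile that is free and not bound as protonated nucleophile, at 50 min

- a reading or a percentage of target counts all its forms, free or not
- what has gone from electrophile into another species counts as reacted, even if it can come back
- the earlier runs do not show how much of nucleophile is bound; that part of a forecast is a guess
- a reading of electrophile is of its free form alone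

The reckoning here runs down a ladder of rates. The first rung is proton transfer, taken as at balance at every moment, with the acid of each turnover sitting on a nucleophile rather than on free base; the earlier runs do not show this, so it is a guess. A turnover x then costs 2 nucleophiles, and the free share of the unused nucleophile is (c(nucleophile, charged) − 2x)/(c(nucleophile, charged) − x). On that count nucleophile is the limiting reagent, allowing 0.188 M of turnover against 0.25 M of electrophile.

The next rung is the gap between electrophile lost and target found, read as 5 percentage points at 15.0 min in the south-west run.

The last rung here is the turnover. The target reading there, 0.0475 M, gives, as a reading with that reading's scatter, the rate constant counted on free nucleophile, k = 0.0434 /M/min. The time 1/(k c(nucleophile)) is 61.4 min, longer than 50 min, so the flask is reckoned to be still on its way at the asked time. Integrated, x = 0.104 M. With the gap carried over unchanged, as a further guess, c comes to 46.6%, and the free share to 61.6%.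

The forecast gives 48% and 85%, with the words “most nucleophile stays free”; its share stands above this reckoning.

The flask gives 49.7% and 67.1%, the second 18 points below the forecast.

    electrophile + target ⇌ idle adduct, settled at all times (K = 3.30 /M)
    electrophile + nucleophile → acid set free + target (k = 0.0421 /M/min)
    nucleophile + acid set free ⇌ protonated nucleophile, settled at all times (K = 251 /M)
    acid set free + target → side product (k = 0.0464 /M/min)
    target ⇌ isomer of the product (K = 1.16, k = 0.00161 /min)
    acid set free + free base ⇌ salt of the base (K = 6.70 /M, k = 4.34 /M/min)

While free base held at 98.7% of its charge, turnover built up 37.5% target, bound forms counted, and 1.21% isomer of the product. At 50 min the flask held 0.0916 M protonated nucleophile against 0.00314 M salt of the base and 0.00196 M acid set free.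

In the neighbour with 0.94 M nucleophile, k gives x = 0.193 M and a free share of 74.2%. The simulation gives 77.7%.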